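(Readings and results were generated by integration with constants of no real substance, and the scatter is random.)

The reckoning starts from the late readings of the epsilon run, where target shows its slope; the eta run is read from its first reading to its last, so its slope has the lag in it.

| flask | starting material | protic impurity | capture agent | temperature | remark | time |
|---|---|---|---|---|---|---|
| eta | 0.33 M | 0.033 M | 0.066 M | 58 °C | run made earlier |  |
| epsilon | 0.49 M | 0.033 M | 0.066 M | 74 °C | run made earlier |  |
| south | 0.66 M | 0.0330 M | 0.0660 M | 60 °C |  | 3.0 d |
| north-west | 0.66 M | 0.0330 M | 0.0660 M | 70 °C |  | 3.0 d |

- eta (time / d: target / %): 0.500: 1.1; 1.04: 0; 1.25: 1.3; 2.08: 1.9; 2.50: 6.7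
- epsilon (time / h: target / %): 6.00: 2.7; 12.0: 6.4; 15.0: 8.8; 25.0: 17.1; 30.0: 20.3

(standard deviation of a reading: 1 percentage point)

- which of the two there is more of at the end, counted by the starting material in each, south (side product / target)
- which of the two there is more of at the end, counted by the starting material in each, north-west (side product / target)
- final target, as a percentage of the starting material charged, in south
- final target, as a percentage of the starting material charged, in north-west

- percentages count the starting material that a species holds: one side product counts as two
- steps thought possible: starting material -> intermediate A; intermediate A -> intermediate B; intermediate B -> intermediate C; intermediate C -> target; starting material + protic impurity -> quenched substrate; intermediate B + capture agent -> trapped intermediate; starting material + intermediate A -> side product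

In the epsilon run, target climbs from 6.4 % at 12.0 h to 20.3 % at 30.0 h, a slope of 0.00772 h⁻¹ as a fraction of the charge. The eta run, read from its first to its last reading, gives 0.00117 h⁻¹, a rough reading because each point scatters by 1 percentage point. I take this fraction to be independent of the charge, as for a first-order step, and its logarithm to be straight in temperature. North-west then has a late slope, the fraction of the charge turned into target per hour once the lag (induction period) is over, of 0.00481 h⁻¹, and south has 0.00148 h⁻¹.

A first round, slope times time, gives 34.7 % in north-west. A second round puts the lag back in. The epsilon line falls short of its slope times time by 2.87 %, and I assume that the lag stretches as the slope shrinks, so this loss stays the same. My reckoning thus gives 31.8 % in north-west and 7.77 % in south. The readings hold no side product, so it gives no choice for that comparison.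

The forecast says 6 % for south and 23 % for north-west, lower than my figures, and expects that “side product wins when cool and target when hot”.

    starting material → intermediate A (k = 0.00260 min⁻¹, Ea = 102 kJ mol⁻¹)
    intermediate A → intermediate B (k = 5.30 × 10⁻⁵ min⁻¹, Ea = 112 kJ mol⁻¹)
    intermediate B → intermediate C (k = 0.00260 min⁻¹, Ea = 115 kJ mol⁻¹)
    intermediate C → target (k = 0.00130 min⁻¹, Ea = 110 kJ mol⁻¹)
    starting material + protic impurity → quenched substrate (k = 0.00450 M⁻¹ min⁻¹, Ea = 89.0 kJ mol⁻¹)
    intermediate B + capture agent → trapped intermediate (k = 0.0320 M⁻¹ min⁻¹, Ea = 63.0 kJ mol⁻¹)
    starting material + intermediate A → side product (k = 0.00140 M⁻¹ min⁻¹, Ea = 96.0 kJ mol⁻¹)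
    (constants at 60 °C)

North-west ends with 29.0 % of target against 22.1 % of side product, and south with 6.68 % against 23.1 %. Between 1.50 d and 3.00 d, north-west goes from 14.3 % to 29.0 % of target, a slope of 0.00408 h⁻¹, lower than the carried 0.00481 h⁻¹, while intermediate A falls from 52.6 % to 36.3 %.

For north-west read at 20 h, the late slope less the lag loss gives 6.75 %. The computed flask holds 6.66 %.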